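**Plan**

- Retrosynthesis: the flavone is opened at O1–C8a (ring C, giving an aryl 1,3-diketone), then at C2–C3 (Claisen disconnection into a ring B benzoate and a ring A acetophenone), then at the aryl–acetyl bond of ring A.
- Enabling feature: C8a of ring A is para to the C6 oxygen. With C6 as a free phenol between the C5 and C7 methoxy groups, oxidation puts positive charge on the hydrogen-bearing C8a, so the enol oxygen on C2 can become O1.
- Forward: ring B ester 3 (bromination, methoxylation) and ring A ketone 8 (ortho-lithiation, acetylation) are joined by Claisen condensation. Ring C then closes by anodic dehydrogenative C–O cyclization. O6-methylation and one BCl3 operation (benzyl ethers and the chelated 5-methyl ether) finish the synthesis.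
- Stereochemistry: the target has no stereocentre, so nothing has to be set.

Key step: step 7

Remark on the chemistry: flavone numbering (O1, C2 to C8a, primes for ring B) is used for the open-chain precursors too; methyl 3,5-bis(benzyloxy)benzoate and 2,6-dimethoxyphenol are taken as commercial.

**Route**

Step 1
Reactants: 1 methyl 3,5-bis(benzyloxy)benzoate
Product: 2 methyl 3,5-bis(benzyloxy)-2-bromobenzoate
Conditions: NBS (1.05 equiv), MeCN, 0 °C to rt, dark
Reagents that add atoms: N-bromosuccinimide, O=C1CCC(=O)N1Br
Why: Electrophilic aromatic bromination should go to C2, which is ortho to one benzyloxy group and para to the other and less hindered than C4 between the two ethers, while the ionic conditions leave the benzylic CH2 groups alone.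

Step 2
Reactants: 2 methyl 3,5-bis(benzyloxy)-2-bromobenzoate
Product: 3 methyl 3,5-bis(benzyloxy)-2-methoxybenzoate
Conditions: NaOMe (5 equiv), CuBr (10 mol %), MeOH/DMF, 100 °C
Reagents that add atoms: sodium methoxide, [Na+].[O-]C
Why: Ullmann-type copper-catalysed methoxylation of an aryl bromide activated by the ortho ester should install the 2'-methoxy group, the methyl ester being degenerate towards methoxide and the benzyl ethers inert.

Step 3
Reactants: 4 2,6-dimethoxyphenol
Product: 5 1,3-dimethoxy-2-(methoxymethoxy)benzene
Conditions: MOMCl, iPr2NEt, CH2Cl2, 0 °C to rt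
Reagents that add atoms: chloromethyl methyl ether, COCCl
Why: Williamson-type O-alkylation gives the MOM ether, which masks the phenol through the organolithium and enolate steps and is removed by mild acid.

Step 4
Reactants: 5 1,3-dimethoxy-2-(methoxymethoxy)benzene
Product: 8 1-[2,4-dimethoxy-3-(methoxymethoxy)phenyl]ethan-1-one, via aryllithium 6 (not isolated), via lithium tetrahedral adduct 7 (not isolated)
Conditions: n-BuLi, TMEDA, THF, 0 °C; then MeC(O)N(OMe)Me, −78 °C to rt; then aq. NH4Cl
Reagents that add atoms: N-methoxy-N-methylacetamide, CC(=O)N(C)OC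
Why: Directed ortho-metalation can only occur next to a methoxy group (the two such positions are equivalent by symmetry), and the Weinreb ketone synthesis stops at the chelated adduct 7, so a single methyl ketone should result.

Step 5
Reactants: 8 1-[2,4-dimethoxy-3-(methoxymethoxy)phenyl]ethan-1-one; 3 methyl 3,5-bis(benzyloxy)-2-methoxybenzoate
Product: 9 1-[3,5-bis(benzyloxy)-2-methoxyphenyl]-3-[2,4-dimethoxy-3-(methoxymethoxy)phenyl]propane-1,3-dione
Conditions: NaH (3 equiv), THF, 65 °C; then AcOH, H2O
Reagents that add atoms: none
Why: In this crossed Claisen condensation only ketone 8 is enolisable, ester 3 can only be the acceptor, and irreversible deprotonation of the 1,3-diketone drives the reaction.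

Step 6
Reactants: 9 1-[3,5-bis(benzyloxy)-2-methoxyphenyl]-3-[2,4-dimethoxy-3-(methoxymethoxy)phenyl]propane-1,3-dione
Product: 10 1-[3,5-bis(benzyloxy)-2-methoxyphenyl]-3-(3-hydroxy-2,4-dimethoxyphenyl)propane-1,3-dione
Conditions: HCl (2 M), MeOH/THF, 40 °C
Reagents that add atoms: none
Why: Acid-catalysed acetal exchange removes the MOM group, while the benzyl and methyl ethers are stable and the diketone cannot cyclise because ring A has no ortho hydroxyl.

Step 7
Reactants: 10 1-[3,5-bis(benzyloxy)-2-methoxyphenyl]-3-(3-hydroxy-2,4-dimethoxyphenyl)propane-1,3-dione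
Product: 12 2-[3,5-bis(benzyloxy)-2-methoxyphenyl]-6-hydroxy-5,7-dimethoxy-4H-chromen-4-one, via 8aH-dienone 11 (not isolated)
Conditions: graphite anode, Pt cathode, undivided cell, constant current (2 mA cm−2, 2.0–2.2 F mol−1), Bu4NPF6 (0.1 M), HFIP, 5 mM, 25 °C
Reagents that add atoms: none
Why: Proposed new method: anodic two-electron oxidation of the free C6 phenol of 10 (flanked by the C5 and C7 methoxy groups, the most easily oxidised site) in non-nucleophilic HFIP should give a phenoxonium ion with positive charge on C8a, the hydrogen-bearing carbon para to O6, where the enol oxygen on C2 adds to give dienone 11, which loses the C8a proton and tautomerises to the aromatic 6-hydroxychromone 12 while H2 forms at the cathode. The closest known reaction types are oxidative phenol C–O cyclization of 3'-hydroxybenzophenones to xanthones and anodic dehydrogenative lactonization of biaryl-2-carboxylic acids, but an enol oxygen closing a chromone onto a phenol para position has not been shown. Ring C is closed in a six-membered mode by O-attack on the C8a terminus of the ring A cation (6-exo with respect to the C8=C8a bond of the quinoid form), and no stereocentre survives because C8a re-aromatises. Site selectivity between the two carbons ortho to the acyl group is needed: addition at the methoxy-bearing C5 would give only a ketal that cannot aromatise and should re-ionise in HFIP, whereas the C8a adduct is drained irreversibly by tautomerisation. Chemoselectivity for the phenol over ring B and over the diketone is secured by the acyl group that raises the potential of ring B, by the absence of base (no enolate is present) and by limiting the charge to about 2 F per mol. Cyclization must also outrun intermolecular phenol coupling, which the 5 mM dilution and the ortho acyl substituent at the coupling site should ensure.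

Step 8
Reactants: 12 2-[3,5-bis(benzyloxy)-2-methoxyphenyl]-6-hydroxy-5,7-dimethoxy-4H-chromen-4-one
Product: 13 2-[3,5-bis(benzyloxy)-2-methoxyphenyl]-5,6,7-trimethoxy-4H-chromen-4-one
Conditions: MeI, K2CO3, DMF, 40 °C
Reagents that add atoms: iodomethane, CI
Why: Williamson O-methylation of the only free phenol fixes the 6-methoxy group of the target, the chromone and the benzyl ethers being inert to carbonate and iodomethane.

Step 9
Reactants: 13 2-[3,5-bis(benzyloxy)-2-methoxyphenyl]-5,6,7-trimethoxy-4H-chromen-4-one
Product: 14 2-(3,5-dihydroxy-2-methoxyphenyl)-5-hydroxy-6,7-dimethoxy-4H-chromen-4-one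
Conditions: BCl3 (6 equiv), C6HMe5 (6 equiv), CH2Cl2, −78 °C then 0 °C; then H2O
Reagents that add atoms: none
Why: Lewis-acid ether cleavage with BCl3 removes aryl benzyl ethers at low temperature (pentamethylbenzene traps the benzyl cation by Friedel–Crafts alkylation), and on warming the boron chelate between the C4 carbonyl and O5 should direct demethylation to the peri 5-methoxy group only.

**Compound list**

1 | methyl 3,5-bis(benzyloxy)benzoate | COC(=O)c1cc(OCc2ccccc2)cc(OCc2ccccc2)c1 | starting material
2 | methyl 3,5-bis(benzyloxy)-2-bromobenzoate | COC(=O)c1cc(OCc2ccccc2)cc(OCc2ccccc2)c1Br | intermediate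
3 | methyl 3,5-bis(benzyloxy)-2-methoxybenzoate | COC(=O)c1cc(OCc2ccccc2)cc(OCc2ccccc2)c1OC | intermediate
4 | 2,6-dimethoxyphenol | COc1cccc(OC)c1O | starting material
5 | 1,3-dimethoxy-2-(methoxymethoxy)benzene | COCOc1c(OC)cccc1OC | intermediate
6 | [2,4-dimethoxy-3-(methoxymethoxy)phenyl]lithium | [Li]c1ccc(OC)c(OCOC)c1OC | intermediate
7 | lithium 1-[2,4-dimethoxy-3-(methoxymethoxy)phenyl]-1-[methoxy(methyl)amino]ethan-1-olate (racemic) | CC([O-])(N(C)OC)c1ccc(OC)c(OCOC)c1OC.[Li+] | intermediate
8 | 1-[2,4-dimethoxy-3-(methoxymethoxy)phenyl]ethan-1-one | CC(=O)c1ccc(OC)c(OCOC)c1OC | intermediate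
9 | 1-[3,5-bis(benzyloxy)-2-methoxyphenyl]-3-[2,4-dimethoxy-3-(methoxymethoxy)phenyl]propane-1,3-dione | COCOc1c(OC)ccc(C(=O)CC(=O)c2cc(OCc3ccccc3)cc(OCc3ccccc3)c2OC)c1OC | intermediate
10 | 1-[3,5-bis(benzyloxy)-2-methoxyphenyl]-3-(3-hydroxy-2,4-dimethoxyphenyl)propane-1,3-dione | COc1ccc(C(=O)CC(=O)c2cc(OCc3ccccc3)cc(OCc3ccccc3)c2OC)c(OC)c1O | intermediate
11 | 2-[3,5-bis(benzyloxy)-2-methoxyphenyl]-5,7-dimethoxy-8aH-chromene-4,6-dione (C8a sp3 with H, racemic) | COC1=CC2OC(c3cc(OCc4ccccc4)cc(OCc4ccccc4)c3OC)=CC(=O)C2=C(OC)C1=O | intermediate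
12 | 2-[3,5-bis(benzyloxy)-2-methoxyphenyl]-6-hydroxy-5,7-dimethoxy-4H-chromen-4-one | COc1cc2oc(-c3cc(OCc4ccccc4)cc(OCc4ccccc4)c3OC)cc(=O)c2c(OC)c1O | intermediate
13 | 2-[3,5-bis(benzyloxy)-2-methoxyphenyl]-5,6,7-trimethoxy-4H-chromen-4-one | COc1cc2oc(-c3cc(OCc4ccccc4)cc(OCc4ccccc4)c3OC)cc(=O)c2c(OC)c1OC | intermediate
14 | 2-(3,5-dihydroxy-2-methoxyphenyl)-5-hydroxy-6,7-dimethoxy-4H-chromen-4-one | COc1cc2oc(-c3cc(O)cc(O)c3OC)cc(=O)c2c(O)c1OC | target

**Step count and risks**

Total steps: 9. Longest linear sequence: 7 steps (steps 3 to 9 from 2,6-dimethoxyphenol; equally steps 1, 2 and 5 to 9 from ester 1).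

Steps most likely to fail:

Step 7. The product phenol 12 now carries oxygen para to its hydroxyl and may be oxidised further to quinoid material. Intermolecular phenol coupling or oxidation of the trialkoxylated ring B could also compete with ring closure. Within the same disconnection, a flow cell with partial conversion or PhI(OAc)2 in HFIP would be tried first. The fallback with known chemistry sets out from ester 3 and comes back at 13, bypassing 8 to 12. Ester 3 would be saponified (LiOH, THF/H2O) to 3,5-bis(benzyloxy)-2-methoxybenzoic acid F1 and converted ((COCl)2, cat. DMF, CH2Cl2) into 3,5-bis(benzyloxy)-2-methoxybenzoyl chloride F2. The dilithium dianion of commercial 1-(6-hydroxy-2,3,4-trimethoxyphenyl)ethan-1-one F3 (LiN(SiMe3)2, THF, −78 °C) would be C-acylated by F2 to 1-[3,5-bis(benzyloxy)-2-methoxyphenyl]-3-(6-hydroxy-2,3,4-trimethoxyphenyl)propane-1,3-dione F4, the intermediate of a Baker–Venkataraman flavone synthesis. Acid-catalysed cyclodehydration (TsOH, toluene, 90 °C) would then give 13, the O1–C8a bond being present from the start.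

Step 9. Regiocontrol of ether cleavage may be lost: a neighbouring borate could promote further demethylation at O6 or O2', or the electron-rich ring B could be C-benzylated if cation trapping is incomplete. The fallback sets out from 13 and comes back at 14 by separating the two events. Hydrogenolysis (H2, Pd/C, EtOAc/MeOH) would give 2-(3,5-dihydroxy-2-methoxyphenyl)-5,6,7-trimethoxy-4H-chromen-4-one F5, and chelation-controlled demethylation of the 5-methoxy group alone with AlCl3 in MeCN would then give 14.

Step 2. Substitution at a carbon flanked by the ester and a benzyloxy group may be slow, so that protodebromination or ester cleavage by methoxide takes over. The fallback sets out from 2 and comes back at 3. Miyaura borylation (B2pin2, Pd(OAc)2, SPhos, KOAc, dioxane, 90 °C) would give methyl 3,5-bis(benzyloxy)-2-(4,4,5,5-tetramethyl-1,3,2-dioxaborolan-2-yl)benzoate F6. Oxidation (NaBO3·4H2O, THF/H2O) would give methyl 3,5-bis(benzyloxy)-2-hydroxybenzoate F7, and O-methylation (MeI, K2CO3, acetone) would give 3.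

Further compounds
F1 | step 7 | 3,5-bis(benzyloxy)-2-methoxybenzoic acid | O=C(O)c1cc(OCc2ccccc2)cc(OCc2ccccc2)c1OC
F2 | step 7 | 3,5-bis(benzyloxy)-2-methoxybenzoyl chloride | O=C(Cl)c1cc(OCc2ccccc2)cc(OCc2ccccc2)c1OC
F3 | step 7 | 1-(6-hydroxy-2,3,4-trimethoxyphenyl)ethan-1-one | CC(=O)c1c(O)cc(OC)c(OC)c1OC
F4 | step 7 | 1-[3,5-bis(benzyloxy)-2-methoxyphenyl]-3-(6-hydroxy-2,3,4-trimethoxyphenyl)propane-1,3-dione | COc1cc(O)c(C(=O)CC(=O)c2cc(OCc3ccccc3)cc(OCc3ccccc3)c2OC)c(OC)c1OC
F5 | step 9 | 2-(3,5-dihydroxy-2-methoxyphenyl)-5,6,7-trimethoxy-4H-chromen-4-one | COc1cc2oc(-c3cc(O)cc(O)c3OC)cc(=O)c2c(OC)c1OC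
F6 | step 2 | methyl 3,5-bis(benzyloxy)-2-(4,4,5,5-tetramethyl-1,3,2-dioxaborolan-2-yl)benzoate | COC(=O)c1cc(OCc2ccccc2)cc(OCc2ccccc2)c1B1OC(C)(C)C(C)(C)O1
F7 | step 2 | methyl 3,5-bis(benzyloxy)-2-hydroxybenzoate | COC(=O)c1cc(OCc2ccccc2)cc(OCc2ccccc2)c1O
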